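Ring C of the flavonol is cut between C3 and C4. Both carbons bear oxygen in the target (C3–O–sulfate, C4=O), so both can start as aldehyde carbons: the ring A formyl group (C4) and the formyl group of an α-aryloxy arylacetaldehyde (C3), already linked through O1 and C2. One SmI2 ketyl coupling of this dialdehyde forms C3–C4, closes ring C and keeps both oxygens as a 3,4-diol; double oxidation then gives the flavonol with O3 as its only free hydroxyl. The precursor carries benzyl ethers on O5, O7 and O3' and a MOM ether on O4', and is assembled by Mitsunobu etherification of a mandelate with the ring A phenol.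

Key step: step 9

Assumption: the target is drawn as the free bis(hydrogen sulfate); it and its benzylated precursor 16 are handled as disodium salts and are listed in the neutral acid form.

Remark on stereochemistry: compounds 6 to 13 are racemic, with one enantiomer drawn. The target has no stereocentre.

Remark on the precursor: the dialdehyde is made in the last step before the coupling and is not purified, because its α-aryl-α-aryloxy aldehyde is enolisable. The benzylic ether is made by a Mitsunobu reaction, so no ionisation-prone p-alkoxybenzylic halide is needed.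

Step 1
Reactants: 1 2,4,6-trihydroxybenzaldehyde
Product: 2 2,4-bis(benzyloxy)-6-hydroxybenzaldehyde
Conditions: BnBr (2.05 equiv), K2CO3 (2.2 equiv), DMF, 0 °C to rt
Reagents that add atoms: benzyl bromide, BrCc1ccccc1
Why: Williamson etherification; the para hydroxyl and one ortho hydroxyl are alkylated, while the last ortho hydroxyl, held in a hydrogen bond to the formyl oxygen, is the least nucleophilic and should stay free.

Step 2
Reactants: 3 3,4-dihydroxybenzaldehyde
Product: 4 3-hydroxy-4-(methoxymethoxy)benzaldehyde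
Conditions: MOMCl (1.05 equiv), K2CO3 (1.1 equiv), acetone, 0 °C to rt
Reagents that add atoms: chloromethyl methyl ether, COCCl
Why: Regioselective O-alkylation; the hydroxyl para to the formyl group is the more acidic one, so one equivalent of weak base should form its phenoxide selectively and only O4 is alkylated.

Step 3
Reactants: 4 3-hydroxy-4-(methoxymethoxy)benzaldehyde
Product: 5 3-(benzyloxy)-4-(methoxymethoxy)benzaldehyde
Conditions: BnBr (1.2 equiv), K2CO3, DMF, rt
Reagents that add atoms: benzyl bromide, BrCc1ccccc1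
Why: Williamson etherification of the remaining phenol; the MOM acetal is stable to base and cannot migrate.

Step 4
Reactants: 5 3-(benzyloxy)-4-(methoxymethoxy)benzaldehyde
Product: 7 2-[3-(benzyloxy)-4-(methoxymethoxy)phenyl]-2-hydroxyacetic acid, via tribromomethyl carbinol 6 (not isolated)
Conditions: CHBr3, KOH, LiCl, 1,4-dioxane/H2O, 0 °C to rt; then 1 M HCl to pH 3 at 0 °C
Reagents that add atoms: bromoform, BrC(Br)Br; potassium hydroxide, [K+].[OH-]
Why: Jocic–Reeve-type one-carbon homologation; tribromomethanide adds to the aldehyde and hydroxide converts the carbinol into the α-hydroxy acid under basic conditions that leave the MOM acetal and benzyl ether untouched, the new stereocentre forming as a racemate.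

Step 5
Reactants: 7 2-[3-(benzyloxy)-4-(methoxymethoxy)phenyl]-2-hydroxyacetic acid
Product: 8 methyl 2-[3-(benzyloxy)-4-(methoxymethoxy)phenyl]-2-hydroxyacetate
Conditions: MeI, KHCO3, DMF, rt
Reagents that add atoms: iodomethane, CI
Why: SN2 alkylation of the carboxylate; hydrogencarbonate deprotonates only the carboxylic acid, so the secondary hydroxyl should stay free.

Step 6
Reactants: 8 methyl 2-[3-(benzyloxy)-4-(methoxymethoxy)phenyl]-2-hydroxyacetate; 2 2,4-bis(benzyloxy)-6-hydroxybenzaldehyde
Product: 9 methyl 2-[3,5-bis(benzyloxy)-2-formylphenoxy]-2-[3-(benzyloxy)-4-(methoxymethoxy)phenyl]acetate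
Conditions: PPh3, DIAD, THF, 0 °C to rt
Reagents that add atoms: none
Why: Mitsunobu etherification; the acidic chelated phenol of 2 displaces the activated hydroxyl of the α-hydroxy ester at the benzylic carbon (inversion, irrelevant for the racemate), forming the O1–C2 bond without base and so avoiding aldol closure onto the formyl group.

Step 7
Reactants: 9 methyl 2-[3,5-bis(benzyloxy)-2-formylphenoxy]-2-[3-(benzyloxy)-4-(methoxymethoxy)phenyl]acetate
Product: 10 2-[3,5-bis(benzyloxy)-2-(hydroxymethyl)phenoxy]-2-[3-(benzyloxy)-4-(methoxymethoxy)phenyl]ethan-1-ol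
Conditions: LiAlH4, THF, 0 °C; then Na2SO4·10H2O
Reagents that add atoms: none
Why: Hydride reduction of both the ester and the aryl aldehyde to primary alcohols brings C3 and C4 to the same oxidation level for the joint oxidation; ethers and the acetal are inert and the basic quench protects the acid-sensitive trialkoxybenzyl alcohol.

Step 8
Reactants: 10 2-[3,5-bis(benzyloxy)-2-(hydroxymethyl)phenoxy]-2-[3-(benzyloxy)-4-(methoxymethoxy)phenyl]ethan-1-ol
Product: 11 2,4-bis(benzyloxy)-6-{1-[3-(benzyloxy)-4-(methoxymethoxy)phenyl]-2-oxoethoxy}benzaldehyde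
Conditions: Dess–Martin periodinane (2.6 equiv), NaHCO3, CH2Cl2, 0 °C to rt; filtered through Celite and used at once
Reagents that add atoms: none
Why: Dess–Martin oxidation of both primary alcohols; the buffered, non-basic medium should prevent enolisation of the α-aryl-α-aryloxy aldehyde and its aldol closure onto the neighbouring formyl group.

Step 9
Reactants: 11 2,4-bis(benzyloxy)-6-{1-[3-(benzyloxy)-4-(methoxymethoxy)phenyl]-2-oxoethoxy}benzaldehyde
Product: 12 (2R*,3S*,4S*)-5,7-bis(benzyloxy)-2-[3-(benzyloxy)-4-(methoxymethoxy)phenyl]chromane-3,4-diol (2,3-trans-3,4-cis)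
Conditions: SmI2 (0.1 M in THF, 3 equiv), t-BuOH (3 equiv), THF, −78 °C to −20 °C, dialdehyde added slowly to the reductant
Reagents that add atoms: none
Why: This is an SmI2-mediated intramolecular pinacol coupling of a 1,6-dialdehyde, as known for α-alkoxy dialdehydes that give cis-cyclohexanediols: divalent samarium transfers one electron to the aryl-conjugated ring A aldehyde, the samarium-bound ketyl at C4 adds to the samarium-coordinated aliphatic aldehyde carbon C3, and a second electron plus t-BuOH deliver the diol. Ring C (O1–C2–C3–C4–C4a–C8a) closes in a 6-exo-trig mode. C3 and C4 should be set cis because both oxygens stay bound to one trivalent samarium in the cyclisation transition state, and this chelate should lie anti to the pseudo-equatorial C2 aryl group, which gives the 2,3-trans relationship. The step needs carbon–carbon coupling to outrun both simple reduction of the formyl groups and reductive loss of the ring A aryloxide from the α-aryloxy aldehyde; the six-atom tether, the readier reduction of the conjugated aldehyde, low temperature and the absence of HMPA are expected to secure this. Any diastereomer mixture is usable because C2, C3 and C4 all become sp2 in step 10.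

Step 10
Reactants: 12 (2R*,3S*,4S*)-5,7-bis(benzyloxy)-2-[3-(benzyloxy)-4-(methoxymethoxy)phenyl]chromane-3,4-diol
Product: 14 5,7-bis(benzyloxy)-2-[3-(benzyloxy)-4-(methoxymethoxy)phenyl]-3-hydroxy-4H-chromen-4-one, via flavan-3,4-dione 13 (not isolated)
Conditions: (COCl)2 (3 equiv), DMSO (6 equiv), CH2Cl2, −78 °C; then Et3N, −78 °C to rt
Reagents that add atoms: none
Why: Swern oxidation of both carbinols, which does not cleave the glycol C–C bond, gives the 3,4-dione, whose acidic C2–H is removed by Et3N so that it tautomerises to the aromatic 3-hydroxy-4-pyranone, leaving O3 as the only free hydroxyl.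

Step 11
Reactants: 14 5,7-bis(benzyloxy)-2-[3-(benzyloxy)-4-(methoxymethoxy)phenyl]-3-hydroxy-4H-chromen-4-one
Product: 15 5,7-bis(benzyloxy)-2-[3-(benzyloxy)-4-hydroxyphenyl]-3-hydroxy-4H-chromen-4-one
Conditions: conc. HCl (catalytic), MeOH/THF, 45 °C
Reagents that add atoms: none
Why: Acid-catalysed transacetalisation of the aryl MOM ether to methanol; benzyl ethers and the flavonol core should be stable to dilute methanolic acid at this temperature.

Step 12
Reactants: 15 5,7-bis(benzyloxy)-2-[3-(benzyloxy)-4-hydroxyphenyl]-3-hydroxy-4H-chromen-4-one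
Product: 16 5,7,3'-tri-O-benzylquercetin 3,4'-bis(hydrogen sulfate)
Conditions: SO3·pyridine (8 equiv), pyridine/DMF, 50 °C; then cation exchange resin (Na+ form)
Reagents that add atoms: sulfur trioxide–pyridine complex, O=S(=O)([O-])[n+]1ccccc1
Why: O-sulfation with an amine–SO3 complex; O3 and O4' are the only free hydroxyls, so excess reagent should sulfate both, and the basic medium keeps the acid-labile aryl sulfates as salts.

Step 13
Reactants: 16 5,7,3'-tri-O-benzylquercetin 3,4'-bis(hydrogen sulfate)
Product: 17 quercetin 3,4'-bis(hydrogen sulfate)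
Conditions: H2 (1 atm), Pd/C (10 wt % palladium on carbon), MeOH/THF/H2O, rt
Reagents that add atoms: none
Why: Hydrogenolysis of the three benzyl ethers over palladium on carbon; aryl sulfate salts and the C2=C3 bond of the flavonol should not be reduced under these mild conditions, and pyridine was removed in step 12 because it would inhibit the catalyst.

Compound list

1 | 2,4,6-trihydroxybenzaldehyde | O=Cc1c(O)cc(O)cc1O | starting material
2 | 2,4-bis(benzyloxy)-6-hydroxybenzaldehyde | O=Cc1c(O)cc(OCc2ccccc2)cc1OCc1ccccc1 | intermediate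
3 | 3,4-dihydroxybenzaldehyde | O=Cc1ccc(O)c(O)c1 | starting material
4 | 3-hydroxy-4-(methoxymethoxy)benzaldehyde | COCOc1ccc(C=O)cc1O | intermediate
5 | 3-(benzyloxy)-4-(methoxymethoxy)benzaldehyde | COCOc1ccc(C=O)cc1OCc1ccccc1 | intermediate
6 | 1-[3-(benzyloxy)-4-(methoxymethoxy)phenyl]-2,2,2-tribromoethan-1-ol (racemic, one enantiomer drawn) | COCOc1ccc(cc1OCc1ccccc1)[C@H](C(Br)(Br)Br)O | intermediate (not isolated)
7 | 2-[3-(benzyloxy)-4-(methoxymethoxy)phenyl]-2-hydroxyacetic acid (racemic, one enantiomer drawn) | COCOc1ccc(cc1OCc1ccccc1)[C@@H](C(=O)O)O | intermediate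
8 | methyl 2-[3-(benzyloxy)-4-(methoxymethoxy)phenyl]-2-hydroxyacetate (racemic, one enantiomer drawn) | COCOc1ccc(cc1OCc1ccccc1)[C@@H](C(=O)OC)O | intermediate
9 | methyl 2-[3,5-bis(benzyloxy)-2-formylphenoxy]-2-[3-(benzyloxy)-4-(methoxymethoxy)phenyl]acetate (racemic, one enantiomer drawn) | COCOc1ccc(cc1OCc1ccccc1)[C@H](C(=O)OC)Oc1cc(OCc2ccccc2)cc(OCc2ccccc2)c1C=O | intermediate
10 | 2-[3,5-bis(benzyloxy)-2-(hydroxymethyl)phenoxy]-2-[3-(benzyloxy)-4-(methoxymethoxy)phenyl]ethan-1-ol (racemic, one enantiomer drawn) | COCOc1ccc(cc1OCc1ccccc1)[C@H](CO)Oc1cc(OCc2ccccc2)cc(OCc2ccccc2)c1CO | intermediate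
11 | 2,4-bis(benzyloxy)-6-{1-[3-(benzyloxy)-4-(methoxymethoxy)phenyl]-2-oxoethoxy}benzaldehyde (racemic, one enantiomer drawn) | COCOc1ccc(cc1OCc1ccccc1)[C@H](C=O)Oc1cc(OCc2ccccc2)cc(OCc2ccccc2)c1C=O | intermediate
12 | (2R*,3S*,4S*)-5,7-bis(benzyloxy)-2-[3-(benzyloxy)-4-(methoxymethoxy)phenyl]chromane-3,4-diol, 2,3-trans-3,4-cis (racemic, one enantiomer drawn) | COCOc1ccc(cc1OCc1ccccc1)[C@@H]1[C@H]([C@H](c2c(OCc3ccccc3)cc(OCc3ccccc3)cc2O1)O)O | intermediate
13 | 5,7-bis(benzyloxy)-2-[3-(benzyloxy)-4-(methoxymethoxy)phenyl]chromane-3,4-dione (racemic, one enantiomer drawn) | COCOc1ccc(cc1OCc1ccccc1)[C@@H]1C(=O)C(=O)c2c(OCc3ccccc3)cc(OCc3ccccc3)cc2O1 | intermediate (not isolated)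
14 | 5,7-bis(benzyloxy)-2-[3-(benzyloxy)-4-(methoxymethoxy)phenyl]-3-hydroxy-4H-chromen-4-one | O=c1c(O)c(-c2ccc(OCOC)c(OCc3ccccc3)c2)oc2cc(OCc3ccccc3)cc(OCc3ccccc3)c12 | intermediate
15 | 5,7-bis(benzyloxy)-2-[3-(benzyloxy)-4-hydroxyphenyl]-3-hydroxy-4H-chromen-4-one | O=c1c(O)c(-c2ccc(O)c(OCc3ccccc3)c2)oc2cc(OCc3ccccc3)cc(OCc3ccccc3)c12 | intermediate
16 | 5,7,3'-tri-O-benzylquercetin 3,4'-bis(hydrogen sulfate) | O=c1c(OS(=O)(=O)O)c(-c2ccc(OS(=O)(=O)O)c(OCc3ccccc3)c2)oc2cc(OCc3ccccc3)cc(OCc3ccccc3)c12 | intermediate
17 | quercetin 3,4'-bis(hydrogen sulfate) | O=c1c(OS(=O)(=O)O)c(-c2ccc(OS(=O)(=O)O)c(O)c2)oc2cc(O)cc(O)c12 | target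

Total step count: 13.
Longest linear sequence: 12 steps (steps 2 to 13, from 3,4-dihydroxybenzaldehyde).

Steps most likely to fail

Step 9. The electron may go to the aliphatic aldehyde first, after which the ring A aryloxide is expelled, or both formyl groups may simply be reduced without carbon–carbon bond formation. The fallback sets out from 5 and returns at 14, closing ring C at O1–C2 instead. Claisen–Schmidt condensation of 5 with commercial 1-[2,4-bis(benzyloxy)-6-hydroxyphenyl]ethanone (KOH, EtOH, rt) should give the chalcone (E)-1-[2,4-bis(benzyloxy)-6-hydroxyphenyl]-3-[3-(benzyloxy)-4-(methoxymethoxy)phenyl]prop-2-en-1-one F1. Algar–Flynn–Oyamada oxidation (H2O2, NaOH, MeOH/THF, kept at 0 °C to disfavour aurone formation) then leads directly to flavonol 14.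

Step 10. The C3–C4 glycol bond may be cleaved oxidatively, or the doubly donor-activated benzylic C4 may ionise while the alcohol is activated. The fallback sets out from 12 and returns at 14, oxidising the two carbinols separately. DDQ (CH2Cl2, rt) should oxidise only the electron-rich benzylic C4 carbinol to the dihydroflavonol (2R*,3R*)-5,7-bis(benzyloxy)-2-[3-(benzyloxy)-4-(methoxymethoxy)phenyl]-3-hydroxychroman-4-one F2. Dehydrogenation with I2 and KOAc in EtOH at 70 °C then gives 14.

Step 6. The p-alkoxybenzylic oxyphosphonium ion may ionise and be captured by the hydrazide while the chelated phenol reacts too slowly. The fallback sets out from 8 and returns at 9, replacing the redox condensation by a two-stage SN2 sequence. Appel bromination (CBr4, PPh3, CH2Cl2, 0 °C) converts 8 into methyl 2-bromo-2-[3-(benzyloxy)-4-(methoxymethoxy)phenyl]acetate F3. Phenol 2 is then O-alkylated by F3 with Cs2CO3 in DMF at 0 °C to rt.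

Further compounds

F1 | step 9 | (E)-1-[2,4-bis(benzyloxy)-6-hydroxyphenyl]-3-[3-(benzyloxy)-4-(methoxymethoxy)phenyl]prop-2-en-1-one | COCOc1ccc(/C=C/C(=O)c2c(O)cc(OCc3ccccc3)cc2OCc2ccccc2)cc1OCc1ccccc1
F2 | step 10 | (2R*,3R*)-5,7-bis(benzyloxy)-2-[3-(benzyloxy)-4-(methoxymethoxy)phenyl]-3-hydroxychroman-4-one (racemic, one enantiomer drawn) | COCOc1ccc(cc1OCc1ccccc1)[C@@H]1[C@H](C(=O)c2c(OCc3ccccc3)cc(OCc3ccccc3)cc2O1)O
F3 | step 6 | methyl 2-bromo-2-[3-(benzyloxy)-4-(methoxymethoxy)phenyl]acetate (racemic, one enantiomer drawn) | COCOc1ccc(cc1OCc1ccccc1)[C@H](C(=O)OC)Br
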